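**The question.** Chain length is asked of alder and oak, and it follows from the links made. Each link removes two ends, while quenched ends stay counted. With S the sum of both end-group charges and L the links, the average length is X = S/(S − 2L).

| setting | south | north | east | alder | oak |
|---|---|---|---|---|---|
| first end groups | 0.80 M | 0.80 M | 0.80 M | 0.80 M | 0.80 M |
| second end groups | 0.68 M | 1.1 M | 1.3 M | 0.800 M | 1.50 M |
| protic impurity | 0.080 M | 0.080 M | 0.080 M | 0.0800 M | 0.0800 M |
| remark | run made earlier | run made earlier | run made earlier |  |  |
| time |  |  |  | 10 d | 10 d |

| run | time / d | links / % | first end groups / % |
|---|---|---|---|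
| south | 0.833 | 46.6 | 51.5 |
| south | 2.50 | 65.7 | 34.5 |
| south | 5.00 | 70.5 | 28.3 |
| south | 8.00 | 76.2 | 25.8 |
| south | 10.0 | 74.3 | 25.7 |
| north | 0.833 | 66.8 | 33.9 |
| north | 2.50 | 88.1 | 11.2 |
| north | 5.00 | 96.0 | 3.7 |
| north | 8.00 | 98.8 | 2.1 |
| north | 10.0 | 99.1 | 1.7 |
| east | 0.833 | 73.2 | 26.3 |
| east | 1.67 | 87.8 | 13.0 |
| east | 3.00 | 97.2 | 5.7 |
| east | 5.00 | 102.1 | 0.7 |
| east | 10.0 | 101.1 | 0.4 |

(each reading ± 1 percentage point)

- each molecule carries two end groups: a chain counts once for every two ends that are left, dead ends included; the units are half of the end groups of the two monomers charged
- steps that have been proposed: released group -> by-product carried off; first end groups + second end groups <-> links + released group; second end groups + protic impurity -> quenched reagent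

* which of the two ends with the longer chains by the average number of monomer units in a chain (unreacted monomers counted as chains of one) ("neither" if they lie within 10%) (alder / oak / neither)
* average number of monomer units in a chain (unreacted monomers counted as chains of one) at the end, alder
* average number of monomer units in a chain (unreacted monomers counted as chains of one) at the end, oak

**The cap.** South levels off at 74.3% links, or 0.594 M. Its second ends less its impurity come to 0.600 M. North, with 1.02 M by the same subtraction, exceeds its first ends and reaches 99.1%. Oak gives 1.42 M and alder 0.720 M. This difference is U, the usable second ends. The working rule is that links stop at the smaller of U and the first ends, the limiting reagent.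

**Two ceilings.** Alder's cap is 0.720 M, giving X = 10.0. Oak's cap is 0.80 M, giving X = 3.29.

**Weak link.** Those ceilings assume the cap is reached by 10 d. North's first reading, taken with U, gives a second-order constant k = 0.0798 M⁻¹ h⁻¹. Oak's usable second ends stay in excess but run down from 1.42 M towards 0.620 M, so its rate stays second-order. The integrated second-order law with this k brings its first ends to half their charge in 0.305 d, far shorter than the time allowed, and its ceiling stands. Alder's rate per first end, kB, drifts down with its second ends B. Its ratio of first to second ends grows from 1.11 to 5.14, which leaves B = 0.0193 M and X = 8.06.

**The forecast.** It names alder, with 7.9 for alder, slightly below the figure reckoned here, and 3.28 for oak. It judges that “with the by-product removed, reversal is barely visible”.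

**The result.** Alder ends at 7.81 and oak at 3.29, so alder has the longer chains. At 10.0 d alder still holds 2.80% of its second ends, and at 100 d its length is 10.0.

    released group → by-product carried off (k = 0.110 h⁻¹)
    first end groups + second end groups ⇌ links + released group (K = 2.10, k = 0.0960 M⁻¹ h⁻¹)
    second end groups + protic impurity → quenched reagent (k = 0.540 M⁻¹ h⁻¹)

**Neighbour flask.** This is oak with 2.0 M of first ends. U stays 1.42 M, now below the first ends, so the cap passes to the second ends: links at 71.0% of the first ends and X = 5.30. At 10.0 d the neighbour flask holds 71.0% links, and its chains average 5.30 units.

(The runs come from a simulation for an exercise; noise was put on by code.)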